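You cannot read the ratio at 2.5 min out of these runs, because the dawn run opens at 0.167 d, far later, and the other two open later still. The quick number needs another handle, and the late readings offer one.

the same everywhere: starting material 0.24 M
- spring: coupling partner 0.48 M; catalyst 8 mM; run made earlier
- dawn: coupling partner 0.48 M; catalyst 12 mM; run made earlier
- noon: coupling partner 0.24 M; catalyst 16 mM; run made earlier
- flask: coupling partner 0.480 M; catalyst 16 mM; time 4.0 d

| run | time / d | isomer of the product A / % | target / % | starting material / % |
|---|---|---|---|---|
| spring | 0.250 | 6 | 35 | 46 |
| spring | 0.417 | 7 | 31 | 44 |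
| spring | 0.625 | 12 | 30 | 38 |
| spring | 0.833 | 14 | 32 | 39 |
| spring | 1.25 | 25 | 31 | 36 |
| spring | 2.00 | 33 | 26 | 33 |
| spring | 3.00 | 40 | 19 | 31 |
| dawn | 0.167 | 9 | 30 | 54 |
| dawn | 0.500 | 10 | 37 | 40 |
| dawn | 0.833 | 17 | 33 | 35 |
| dawn | 1.25 | 24 | 30 | 36 |
| dawn | 2.08 | 31 | 23 | 34 |
| dawn | 2.50 | 38 | 22 | 34 |
| dawn | 3.00 | 41 | 19 | 25 |
| noon | 0.250 | 2 | 22 | 68 |
| noon | 0.500 | 8 | 20 | 58 |
| noon | 0.833 | 15 | 16 | 59 |
| noon | 1.67 | 23 | 16 | 53 |
| noon | 3.00 | 29 | 15 | 52 |

(standard deviation of a reading: 2 percentage points)

* ratio of isomer of the product A to target at 2.5 min
* ratio of isomer of the product A to target at 2.0 h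
* ratio of isomer of the product A to target at 4.0 d
* which of isomer of the product A and target there is more of at 4.0 d

- the numbers in the tables scatter with a standard deviation of 2 percentage points

Look for what stays nearly constant. Assume each starting material lost takes one coupling partner with it, and call [target]/([starting material][coupling partner]) the resting quotient. At its last reading the spring run has target over starting material at 0.613, with [coupling partner] at 0.314 M, so its quotient reads 1.95 /M. The noon run ends at 0.288 with 0.125 M, which reads 2.31 /M. Those two ratios differ, but the quotients stand close within the scatter, as a pre-equilibrium would. So I freeze it at 2.13 /M.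

Your flask has the spring charges of starting material and partner, so I take the spring partner level, which puts target over starting material at 0.670. The spring balance lacks 10.0%, and I allow the same here. I have nothing better for the ratio itself, so with yours I get target near 16.4% at 4.0 d, against the 15% in your forecast.

Your forecast stands at 0.01 for 2.5 min, 0.08 for 2.0 h and 3 for 4.0 d, with isomer of the product A ahead, on the ground that the ratio “rises almost linearly with time from near zero”.

The flask gives 0.0589, 0.0977 and 3.21, with 53.0% isomer of the product A against 16.5% target.

    target ⇌ isomer of the product B (K = 0.430, k = 0.130 /h)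
    starting material + coupling partner ⇌ isomer of the product A (K = 28.0 /M, k = 0.0390 /M/h)
    starting material + coupling partner ⇌ target (K = 2.40 /M, k = 0.670 /M/h)
    target + catalyst ⇌ isomer of the product A + catalyst, rate k4*[catalyst]*[target] forward; the back reaction follows from the equilibrium constant (k = 0.510 /M/h)
    coupling partner → decomposition product (k = 8.80 × 10⁻⁵ /h)

In this flask the step between starting material plus coupling partner and target relaxes with a half-life of 0.0563 d at 4.0 d, short against the run, and its backward turnover is 94% of the forward one. The resting quotient of this flask at 4.0 d stands at 2.43 /M, beside the 2.13 /M read from the runs. The neighbouring flask charged with 0.19 M coupling partner holds 10.4% target and 54.3% starting material at 4.0 d, with 0.0795 M partner, a quotient of 2.41 /M.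

Readings and results are calculated with made-up constants, and the scatter is random.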